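**Retrosynthetic overview**

1. The last bond made is the side-chain C6'(sp3)–C7'(sp2) bond (side chain numbered C1'–C15' outward from ring C5). The target is cut into a hex-5-enyl dioxolane ester and (1E,3E,6Z)-1-iodonona-1,3,6-triene, joined by one-pot 9-BBN hydroboration / B-alkyl Suzuki–Miyaura coupling; the route uses no protecting group on the chain or ester.
2. Enabling feature: C1'–C6' is an unbranched, heteroatom-free hexamethylene tether, so its C5'=C6' vinyl precursor hydroborates only at C6'. The ring O1–O2 bond lies between the two fully substituted ring carbons C3 and C5 (no α-H, shielded), so peroxide and ester should tolerate borane, aqueous carbonate and Pd(0). C7' is the terminus of an (E,E)-diene; both coupling carbons start as π-nucleophile termini (vinyl, ethynyl), and C7' is polarity-reversed by hydrozirconation–iodination.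
3. Dioxolane half: C3–CH2CO2Me by silyl ketene acetal addition to the peroxycarbenium ion of a 3-methoxy-1,2-dioxolane; ring from a γ-hydroperoxy ketone; tertiary C5–OO by invertive H2O2 opening of an (R)-oxetane; that centre from Shi epoxidation / Red-Al opening of a carboalumination-derived allylic alcohol.
4. Triene half: (Z)-hex-3-en-1-ol → aldehyde → Takai (E)-vinyl iodide → Sonogashira / desilylation → hydrozirconation–iodination.
5. Ring order: oxirane (step 7, opened in step 8) → oxetane (step 9, opened in step 10) → 1,2-dioxolane (step 13; the only ring of the target, kept to the end).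

Key step: step 15

Remark: the carbinol carbon created in step 6 is carried as an epimer mixture until it is oxidised in step 12 (likewise ring C4 of 15 and ring C3 of 20 and 21), so it is left undefined in the names and SMILES of these compounds.

**Route**

Step 1
Reactants: 1 (Z)-hex-3-en-1-ol
Product: 2 (Z)-hex-3-enal
Conditions: Dess–Martin periodinane, CH2Cl2, 0 °C; solution used at once
Reagents that add atoms: none
Why: Dess–Martin oxidation of the primary alcohol is fast at 0 °C under near-neutral conditions, so the (Z)-β,γ-alkene should not migrate into conjugation before the aldehyde is used in step 2.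

Step 2
Reactants: 2 (Z)-hex-3-enal
Product: 3 (1E,4Z)-1-iodohepta-1,4-diene
Conditions: CrCl2, CHI3, THF–dioxane, 0 °C to rt
Reagents that add atoms: iodoform, IC(I)I
Why: Takai olefination, in which the iodoform-derived geminal dichromium reagent adds to the aldehyde and eliminates to give the (E)-vinyl iodide selectively in a non-basic medium that leaves the skipped Z-alkene in place (the minor 1Z isomer would be removed on AgNO3-doped silica).

Step 3
Reactants: 3 (1E,4Z)-1-iodohepta-1,4-diene
Product: 4 trimethyl[(3E,6Z)-nona-3,6-dien-1-yn-1-yl]silane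
Conditions: Pd(PPh3)2Cl2 (cat.), CuI (cat.), Et3N, THF, rt
Reagents that add atoms: trimethylsilylacetylene, C#C[Si](C)(C)C
Why: Sonogashira coupling of an (E)-alkenyl iodide runs at room temperature with retention of alkene geometry, and the silyl cap prevents alkyne homocoupling and makes the volatile enyne easier to handle.

Step 4
Reactants: 4 trimethyl[(3E,6Z)-nona-3,6-dien-1-yn-1-yl]silane
Product: 5 (3E,6Z)-nona-3,6-dien-1-yne
Conditions: K2CO3 (cat.), MeOH, rt; product kept as a concentrated THF solution
Reagents that add atoms: none
Why: Base-catalysed methanolysis of the C(sp)–Si bond (protodesilylation) is mild enough to leave the 1,4-diene unisomerised.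

Step 5
Reactants: 5 (3E,6Z)-nona-3,6-dien-1-yne
Product: 7 (1E,3E,6Z)-1-iodonona-1,3,6-triene, via alkenylzirconocene chloride 6 (not isolated)
Conditions: Cp2Zr(H)Cl, THF, rt, dark; then I2, THF, −78 to 0 °C
Reagents that add atoms: iodine, II
Why: Hydrozirconation with the Schwartz reagent adds Zr–H syn across the terminal alkyne, with zirconium on the terminal carbon and in preference to the 1,2-disubstituted alkenes, and iodinolysis of the C–Zr bond with retention fixes the 1E geometry.

Step 6
Reactants: 8 oct-1-en-7-yne
Product: 11 (3E)-4-methyldeca-3,9-dien-2-ol (racemic), via alkenyldimethylalane 9 (not isolated), via lithium alkenylalanate 10 (not isolated)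
Conditions: Me3Al, Cp2ZrCl2 (cat.), CH2Cl2, 0 °C to rt; volatiles removed; n-BuLi, THF–hexane, −78 °C; MeCHO, −78 to 0 °C
Reagents that add atoms: trimethylaluminium, C[Al](C)C; acetaldehyde, CC=O
Why: Zirconium-catalysed methylalumination (Negishi carboalumination) adds Me–Al syn to the terminal alkyne far faster than to the terminal alkene, with aluminium on the terminal carbon, so trapping the derived alanate with acetaldehyde should give the (E)-trisubstituted allylic alcohol, whose racemic carbinol centre is removed later.

Step 7
Reactants: 11 (3E)-4-methyldeca-3,9-dien-2-ol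
Product: 12 1-[(2R,3R)-3-(hex-5-en-1-yl)-3-methyloxiran-2-yl]ethan-1-ol (both carbinol epimers)
Conditions: D-fructose-derived Shi ketone (cat.), Oxone, K2CO3, Bu4NHSO4 (cat.), aq. Na2B4O7/EDTA buffer, MeCN–dimethoxymethane, 0 °C
Reagents that add atoms: potassium peroxymonosulfate (Oxone), [K+].[O-]S(=O)(=O)OO
Why: Shi epoxidation, in which the chiral dioxirane epoxidises the trisubstituted (E)-alkene through a spiro transition state (the monosubstituted alkene is a poor substrate) and sets the quaternary epoxide carbon as R under catalyst control, whatever the carbinol configuration.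

Step 8
Reactants: 12 1-[(2R,3R)-3-(hex-5-en-1-yl)-3-methyloxiran-2-yl]ethan-1-ol
Product: 13 (4R)-4-methyldec-9-ene-2,4-diol (C2 epimers)
Conditions: Red-Al, THF, 0 °C to rt; Rochelle salt work-up
Reagents that add atoms: none
Why: Red-Al opening of a 2,3-epoxy alcohol delivers hydride from the alkoxy-bound aluminium to the epoxide carbon next to the carbinol, which gives the 1,3-diol and leaves the tertiary C–O bond (R) untouched.

Step 9
Reactants: 13 (4R)-4-methyldec-9-ene-2,4-diol
Product: 15 (2R)-2-(hex-5-en-1-yl)-2,4-dimethyloxetane (C4 epimers), via secondary mesylate 14 (not isolated)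
Conditions: MsCl, Et3N, CH2Cl2, −20 °C; then KOtBu, THF, 0 °C to rt
Reagents that add atoms: none
Why: Selective mesylation of the secondary hydroxyl followed by 4-exo-tet Williamson ring closure by the tertiary alkoxide gives the oxetane with retention at the quaternary carbon, because its C–O bond is not broken.

Step 10
Reactants: 15 (2R)-2-(hex-5-en-1-yl)-2,4-dimethyloxetane
Product: 16 (4S)-4-hydroperoxy-4-methyldec-9-en-2-ol (C2 epimers)
Conditions: anhydrous H2O2 in Et2O, TMSOTf (cat.), −78 °C
Reagents that add atoms: hydrogen peroxide, OO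
Why: Lewis-acid-promoted opening of an oxetane by hydrogen peroxide occurs at the more substituted ring carbon by backside attack on the silyl-activated ether, so the tertiary hydroperoxide should form with inversion (R-oxetane to S-hydroperoxide), a reaction type with precedent for enantioenriched 2,2-dialkyloxetanes.

Step 11
Reactants: 16 (4S)-4-hydroperoxy-4-methyldec-9-en-2-ol
Product: 17 (4S)-4-methyl-4-[(triethylsilyl)peroxy]dec-9-en-2-ol
Conditions: Et3SiCl, Et3N, DMAP (cat.), CH2Cl2, −40 to 0 °C
Reagents that add atoms: chlorotriethylsilane, CC[Si](Cl)(CC)CC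
Why: Chemoselective silylation, since the hydroperoxide (pKa about 13, α-effect nucleophile) is deprotonated and silylated far faster than the secondary alcohol (pKa about 17), which stays free for oxidation.

Step 12
Reactants: 17 (4S)-4-methyl-4-[(triethylsilyl)peroxy]dec-9-en-2-ol
Product: 18 (4S)-4-methyl-4-[(triethylsilyl)peroxy]dec-9-en-2-one
Conditions: Dess–Martin periodinane, CH2Cl2, 0 °C to rt
Reagents that add atoms: none
Why: Dess–Martin oxidation converts the secondary alcohol into the methyl ketone under conditions that the silyl peroxide and the terminal alkene tolerate, and removes the undefined carbinol centre.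

Step 13
Reactants: 18 (4S)-4-methyl-4-[(triethylsilyl)peroxy]dec-9-en-2-one
Product: 21 (5S)-5-(hex-5-en-1-yl)-3-methoxy-3,5-dimethyl-1,2-dioxolane (C3 epimers), via hydroperoxy ketone 19 (not isolated), via dioxolan-3-ol 20 (not isolated)
Conditions: TsOH·H2O (cat.), MeOH, rt
Reagents that add atoms: methanol, CO
Why: Acid-catalysed methanolysis cleaves the O–Si bond, the freed hydroperoxide adds to the ketone in a 5-exo-trig sense to close the 1,2-dioxolane, and acetal exchange with methanol gives the peroxyketal, while the C5–O bond is untouched so C5 stays S.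

Step 14
Reactants: 21 (5S)-5-(hex-5-en-1-yl)-3-methoxy-3,5-dimethyl-1,2-dioxolane
Product: 22 methyl 2-[(3R,5S)-5-(hex-5-en-1-yl)-3,5-dimethyl-1,2-dioxolan-3-yl]acetate
Conditions: TiCl4, CH2Cl2, −78 °C; chromatographic removal of the 3S epimer
Reagents that add atoms: tert-butyl[(1-methoxyethenyl)oxy]dimethylsilane, C=C(OC)O[Si](C)(C)C(C)(C)C
Why: Mukaiyama-type substitution of a 3-alkoxy-1,2-dioxolane, in which TiCl4 ionises the peroxyketal and the silyl ketene acetal attacks the planar peroxycarbenium carbon on the face anti to the larger C5 substituent (hexenyl rather than methyl), which should favour the 3R,5S (trans-dimethyl) isomer, though the preference is expected to be modest.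

Step 15
Reactants: 22 methyl 2-[(3R,5S)-5-(hex-5-en-1-yl)-3,5-dimethyl-1,2-dioxolan-3-yl]acetate; 7 (1E,3E,6Z)-1-iodonona-1,3,6-triene
Product: 24 methyl 2-[(3R,5S)-3,5-dimethyl-5-[(7E,9E,12Z)-pentadeca-7,9,12-trien-1-yl]-1,2-dioxolan-3-yl]acetate, via B-alkyl-9-BBN 23 (not isolated)
Conditions: 9-BBN (0.5 M in THF), 0 °C to rt; then 3 M aq. Cs2CO3, 7, Pd(dppf)Cl2·CH2Cl2 (cat.), AsPh3 (cat.), DMF, rt, dark
Reagents that add atoms: none
Why: 9-BBN adds B–H syn and anti-Markovnikov to the monosubstituted C5'=C6' alkene to give the primary alkylborane 23; Pd(0) then inserts into the C–I bond of 7 with retention, the base-activated borate transfers the primary alkyl group to palladium, and reductive elimination forms the C6'–C7' bond. The closest known reaction type is the B-alkyl Suzuki–Miyaura coupling of B-alkyl-9-BBN reagents with (E)-alkenyl and dienyl iodides under Pd(dppf)Cl2/AsPh3/Cs2CO3 at room temperature, a standard way to join polyene halves at an sp3–sp2 bond. No ring is closed; the 1,2-dioxolane made in step 13 is carried through unchanged. No stereocentre is created: the 7E,9E,12Z geometry is fixed in 7 and transferred with retention, and ring C3 and C5 are not involved. The step needs chemoselectivity for the terminal alkene over the ester carbonyl and the O–O bond, and a peroxide that resists Pd(0) and base: 9-BBN reacts with a monosubstituted alkene far faster than with an ester or a hindered di-tertiary peroxide, both peroxide carbons are fully substituted (no α-hydrogen for Kornblum–DeLaMare cleavage, steric shielding against O–O insertion), and the iodide with its internal alkenes is added only after the aqueous base has destroyed excess borane. AsPh3 and the wide-bite-angle dppf ligand speed up transmetalation and reductive elimination relative to β-hydride elimination, and room temperature in the dark should keep the skipped triene from isomerising.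

**Compound list**

1 | (Z)-hex-3-en-1-ol | CC/C=C\CCO | starting material
2 | (Z)-hex-3-enal | CC/C=C\CC=O | intermediate
3 | (1E,4Z)-1-iodohepta-1,4-diene | CC/C=C\C/C=C/I | intermediate
4 | trimethyl[(3E,6Z)-nona-3,6-dien-1-yn-1-yl]silane | CC/C=C\C/C=C/C#C[Si](C)(C)C | intermediate
5 | (3E,6Z)-nona-3,6-dien-1-yne | CC/C=C\C/C=C/C#C | intermediate
6 | chlorobis(cyclopentadienyl)[(1E,3E,6Z)-nona-1,3,6-trien-1-yl]zirconium | CC/C=C\C/C=C/C=C/[Zr](Cl)(C1C=CC=C1)C1C=CC=C1 | intermediate (not isolated)
7 | (1E,3E,6Z)-1-iodonona-1,3,6-triene | CC/C=C\C/C=C/C=C/I | intermediate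
8 | oct-1-en-7-yne | C=CCCCCC#C | starting material
9 | dimethyl[(1E)-2-methylocta-1,7-dien-1-yl]alumane | C[Al](C)/C=C(\C)CCCCC=C | intermediate (not isolated)
10 | lithium butyldimethyl[(1E)-2-methylocta-1,7-dien-1-yl]aluminate | [Li+].CCCC[Al-](C)(C)/C=C(\C)CCCCC=C | intermediate (not isolated)
11 | (3E)-4-methyldeca-3,9-dien-2-ol (racemic) | CC(O)/C=C(\C)CCCCC=C | intermediate
12 | 1-[(2R,3R)-3-(hex-5-en-1-yl)-3-methyloxiran-2-yl]ethan-1-ol (carbinol epimers) | CC(O)[C@H]1O[C@]1(C)CCCCC=C | intermediate
13 | (4R)-4-methyldec-9-ene-2,4-diol (C2 epimers) | CC(O)C[C@](C)(O)CCCCC=C | intermediate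
14 | (4R)-4-hydroxy-4-methyldec-9-en-2-yl methanesulfonate | CC(OS(C)(=O)=O)C[C@](C)(O)CCCCC=C | intermediate (not isolated)
15 | (2R)-2-(hex-5-en-1-yl)-2,4-dimethyloxetane (C4 epimers) | C[C@@]1(CCCCC=C)CC(C)O1 | intermediate
16 | (4S)-4-hydroperoxy-4-methyldec-9-en-2-ol (C2 epimers) | CC(O)C[C@@](C)(OO)CCCCC=C | intermediate
17 | (4S)-4-methyl-4-[(triethylsilyl)peroxy]dec-9-en-2-ol | CC(O)C[C@@](C)(OO[Si](CC)(CC)CC)CCCCC=C | intermediate
18 | (4S)-4-methyl-4-[(triethylsilyl)peroxy]dec-9-en-2-one | CC(=O)C[C@@](C)(OO[Si](CC)(CC)CC)CCCCC=C | intermediate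
19 | (4S)-4-hydroperoxy-4-methyldec-9-en-2-one | CC(=O)C[C@@](C)(OO)CCCCC=C | intermediate (not isolated)
20 | (5S)-5-(hex-5-en-1-yl)-3,5-dimethyl-1,2-dioxolan-3-ol | CC1(O)C[C@](C)(CCCCC=C)OO1 | intermediate (not isolated)
21 | (5S)-5-(hex-5-en-1-yl)-3-methoxy-3,5-dimethyl-1,2-dioxolane (C3 epimers) | COC1(C)C[C@](C)(CCCCC=C)OO1 | intermediate
22 | methyl 2-[(3R,5S)-5-(hex-5-en-1-yl)-3,5-dimethyl-1,2-dioxolan-3-yl]acetate | C=CCCCC[C@@]1(C)C[C@](C)(CC(=O)OC)OO1 | intermediate
23 | methyl 2-[(3R,5S)-5-[6-(9-borabicyclo[3.3.1]nonan-9-yl)hexyl]-3,5-dimethyl-1,2-dioxolan-3-yl]acetate | B1(C2CCCC1CCC2)CCCCCC[C@@]3(C)C[C@](C)(CC(=O)OC)OO3 | intermediate (not isolated)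
24 | methyl 2-[(3R,5S)-3,5-dimethyl-5-[(7E,9E,12Z)-pentadeca-7,9,12-trien-1-yl]-1,2-dioxolan-3-yl]acetate | CC/C=C\C/C=C/C=C/CCCCCC[C@@]1(C)C[C@](C)(CC(=O)OC)OO1 | target

**Step count and risks**

Total step count: 15. Longest linear sequence: 10 steps (steps 6 to 15).

Steps most likely to fail:

1. Step 15. The primary alkyl group may transfer too slowly from boron to palladium, so that protodeboronation, β-hydride elimination and palladium- or base-induced degradation of the peroxide and the ester compete. The fallback sets out from 22 (and uses 5) and comes back at 24. Anti-Markovnikov hydration of 22 (9-BBN, then NaBO3·4H2O) should give the primary alcohol methyl 2-[(3R,5S)-5-(6-hydroxyhexyl)-3,5-dimethyl-1,2-dioxolan-3-yl]acetate F1. An Appel reaction (CBr4, PPh3, CH2Cl2, 0 °C) should convert it into the bromide methyl 2-[(3R,5S)-5-(6-bromohexyl)-3,5-dimethyl-1,2-dioxolan-3-yl]acetate F2. Enyne 5 is hydrozirconated to 6 as in step 5, and 6 is coupled with F2 under ligand-free palladium catalysis (Pd(acac)2, LiBr, THF–NMP, 55 °C; alkenylzirconium–alkyl bromide Negishi-type coupling). This forms the same bond with the roles of the partners reversed, without base or boron at the coupling stage, and the syn hydrozirconation sets the 7E geometry; the product is 24.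

2. Step 14. Facial selectivity in the attack on the planar peroxycarbenium ion may be poor, because ring C5 carries two groups of similar size. The fallback sets out from 21 and comes back at 22. Step 14 is run as written and the unwanted epimer methyl 2-[(3S,5S)-5-(hex-5-en-1-yl)-3,5-dimethyl-1,2-dioxolan-3-yl]acetate F3 is collected. Under the amine/fluoroalcohol conditions used for intramolecular hydroperoxide conjugate additions (Et2NH, CF3CH2OH), F3 should open by E1cB elimination to the hydroperoxy enoate methyl (5S)-5-hydroperoxy-3,5-dimethylundeca-2,10-dienoate F4. F4 recloses 5-exo-trig (peroxy-Michael addition) to a mixture of 22 and F3, so separation and recycling convert the wrong epimer into 22 under thermodynamic rather than kinetic control.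

3. Step 10. The activated oxetane may ionise partly to a tertiary carbocation, with loss of configurational purity at the future ring C5, or be attacked at the secondary carbon. The fallback sets out from 22 of reduced enantiomeric purity and comes back at 22. Saponification (LiOH, THF–H2O) should give 2-[(3R,5S)-5-(hex-5-en-1-yl)-3,5-dimethyl-1,2-dioxolan-3-yl]acetic acid F5. Classical resolution by crystallisation of its 1-phenylethylammonium salt F6 (amine enantiomer chosen to crystallise the 3R,5S acid), acidification and re-esterification (TMSCHN2, MeOH–toluene) should return enantiopure 22.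

**Further compounds**

F1 | step 15 | methyl 2-[(3R,5S)-5-(6-hydroxyhexyl)-3,5-dimethyl-1,2-dioxolan-3-yl]acetate | OCCCCCC[C@@]1(C)C[C@](C)(CC(=O)OC)OO1
F2 | step 15 | methyl 2-[(3R,5S)-5-(6-bromohexyl)-3,5-dimethyl-1,2-dioxolan-3-yl]acetate | BrCCCCCC[C@@]1(C)C[C@](C)(CC(=O)OC)OO1
F3 | step 14 | methyl 2-[(3S,5S)-5-(hex-5-en-1-yl)-3,5-dimethyl-1,2-dioxolan-3-yl]acetate | C=CCCCC[C@@]1(C)C[C@@](C)(CC(=O)OC)OO1
F4 | step 14 | methyl (5S)-5-hydroperoxy-3,5-dimethylundeca-2,10-dienoate (E/Z mixture) | COC(=O)C=C(C)C[C@@](C)(OO)CCCCC=C
F5 | step 10 | 2-[(3R,5S)-5-(hex-5-en-1-yl)-3,5-dimethyl-1,2-dioxolan-3-yl]acetic acid | C=CCCCC[C@@]1(C)C[C@](C)(CC(=O)O)OO1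
F6 | step 10 | 1-phenylethylammonium 2-[(3R,5S)-5-(hex-5-en-1-yl)-3,5-dimethyl-1,2-dioxolan-3-yl]acetate (the amine, a single enantiomer, is drawn without its configuration) | C=CCCCC[C@@]1(C)C[C@](C)(CC(=O)[O-])OO1.CC([NH3+])c1ccccc1
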